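## Analysis of the target

Target 19 is a (2S)-flavanone: a chroman-4-one (ring A fused to the pyranone ring C) that carries ring B at C2. Ring A is a phloroglucinol-type ring with hydroxyls at C5 and C7, the ring oxygen O1 at C8a and a prenyl group at C8. Ring B is a catechol (3'-OH, 4'-OH) with a second prenyl group at C5'. C2 is the only stereocentre; it is benzylic, bonded to O1 and β to the C4 ketone, so it is lost whenever ring C opens to the 2'-hydroxychalcone, readily with base and more slowly with acid. Each prenyl group sits ortho to a phenol (C8 next to 7-OH, C5' next to 4'-OH), so acid can add the phenol across the alkene to a 2,2-dimethylchroman; the alkenes also exclude hydrogenolysis and strong electrophiles, and the catechol is easily oxidised. The main difficulty is regiochemical: in a 5,7-dioxygenated ring A the carbons C6 and C8 are both flanked by two oxygens and differ only in that one neighbour is the 5-hydroxyl and the other is O1. The strategy rests on that C5 hydroxyl: it lies peri to the C4 carbonyl, and in the 5-deoxy compound the C5–H bond is the one aromatic C–H bond within reach of the ketone oxygen. Without O5, ring A comes from a resorcinol ketone in which the carbon between the two oxygens is the favoured site for the prenyl group, and the missing oxygen can be put in last under direction by the ketone.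

## Retrosynthetic reasoning

**19 to 18.** The last operation cuts only the three acetal O–CH2 bonds at O7, O3' and O4'. One type of protecting group is used for all three phenols; it must survive organolithium, iridium boryl, palladium and mild base chemistry and come off in dilute acid. The 5-hydroxyl of 18 needs no protection because it is hydrogen-bonded to the C4 carbonyl.

**18 to 16.** The C5–O bond is cut, which leads back to the 5-deoxyflavanone 16. This is the disconnection that removes the C6/C8 ambiguity: ring A of 16 is a resorcinol pattern with only one position between two oxygens. The forward reaction has to functionalise one of four aromatic C–H bonds, through boronate 17, and leave two trisubstituted alkenes, three acetals, the ketone and the C2 centre alone. Chelation by the C4 carbonyl is what singles out C5–H.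

**16 to 9 and 15.** The C2–C1' bond is cut. This divides the molecule into two halves of similar size and lets the only stereocentre be set in the joining step, by enantioselective transfer of the aryl group of boronic acid 15 to the β-carbon of chromone 9. Chromone 9 is achiral and robust, so no stereochemical information has to be carried through the synthesis of either half.

**9 to 7.** Ring C is opened at O1–C2 and C2–C3. C2 is a one-carbon unit condensed onto the acetyl methyl of 7 (enaminone 8), and the ring closes through the free 2-hydroxyl. Because the prenyl group of 7 sits next to that hydroxyl, it can only become C8.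

**7 to 1 and 2.** After removal of the acetal (7 to 6), the aryl–prenyl bond is cut as a [3,3] rearrangement: 6 comes from the tertiary allyl ether 5, 5 from alkyne 4 by semi-reduction, and 4 from 1 and 2 by O-alkylation (2 activated as 3). Direct C-prenylation of 1 would give mixtures of C3, C5 and O-alkylation. The rearrangement can deliver carbon only to the two positions ortho to O4, and the hydrogen-bonded 2-hydroxy ketone biases it to C3.

**15 to 13.** The C1'–B bond is cut. Arene 13 is a 1,2,3-trisubstituted benzene whose only C–H bond without an ortho neighbour is the one that becomes C1', so a sterically controlled C–H borylation gives 14 with no halogenation step that the alkene would not survive. Hydrolysis of 14 gives 15.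

**13 to 10.** The C5'–prenyl bond is cut by directed ortho-metalation of 11 through aryllithium 12. The acetal groups needed as protection also direct the lithiation; 11 is the bis-acetal of catechol 10.

## Alternatives that were turned down

**Alternative 1:** Ring C is taken apart at three bonds (C4a–C4, C4–C3, O1–C2), giving 2-iodo-3,5-bis(methoxymethoxy)-6-prenylphenol A1, carbon monoxide and 5-ethynyl-1,2-bis(methoxymethoxy)-3-prenylbenzene A2. In the forward direction PdCl2(PPh3)2 and diethylamine would join them in one flask to the tetra-MOM flavone A3, which then has to be reduced enantioselectively at C2–C3.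
- For: three bonds and a ring form in one operation, all four oxygens are present from the start, and no late C–H step is needed. On convergence and bond count per step it is stronger than the chosen route.
- Against: A1 is a pentasubstituted phloroglucinol in which iodine and prenyl must be placed on two positions that are both flanked by oxygens, so the C6/C8 problem moves into the starting material. Five-membered closure to the aurone competes with the six-membered one. The stereocentre then depends on an asymmetric 1,4-reduction of a 2-arylchromone that carries two alkenes; hydrogenation is excluded and hydride methods risk over-reduction at C4.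
- Comparison: the chosen route gives up the one-flask assembly and offers instead an unambiguous ring A and a stereocentre set by an aryl transfer with direct precedent on chromones.

**Alternative 2:** The C2–C3 bond is cut, leading to the diazoketone A4, an aryl diazomethyl ketone whose ortho oxygen carries the ring B benzyl group. Rh2(DOSP)4 (the enantiomer that delivers the drawn C2 configuration) would generate the carbene at C3 and insert it into the benzylic ether C–H bond to give the (2S)-tetra-TBS flavanone A5.
- For: ring closure and the stereocentre come from the same event, and no enone or chalcone intermediate is involved. In concept this is the stronger way to control C2.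
- Against: the ether oxygen O1 is 1,5 to the carbene carbon, so oxonium ylide formation followed by a [1,2]-benzyl shift to a five-membered benzofuranone should compete strongly with six-membered C–H insertion. Prolinate catalysts give their best selectivity with donor/acceptor carbenes, not with a diazoketone of this acceptor-only kind. The two electron-rich alkenes are cyclopropanation traps, four aryl silyl ethers are labile, and the ring A acid behind A4 again needs C6 and C8 to be told apart.
- Comparison: the chosen route uses reaction types that are each known on aryl ketones or chromones and keeps the doubtful selectivity in one step that does not touch C2.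

**Alternative 3:** Ring A is disconnected at C4a–C5 and built last. The precursor is the (2S)-2-aryl-2,3-dihydropyran-4-one A6, whose C6 carries a prenylated β-keto ester chain. Mg(OMe)2 would form the extended enolate, C4a would acylate on the ester carbon, and loss of methanol and tautomerisation would give (2S)-5,7-dihydroxy-3',4'-bis(methoxymethoxy)-8,5'-diprenylflavanone A7.
- For: the prenyl-bearing carbon is a chain carbon, so the C8 position is fixed by construction. On regiochemical certainty it is equal to the chosen route, and it needs no precious-metal C–H step.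
- Against: A6 requires a long linear assembly (an asymmetric route to the dihydropyranone, then a prenylated diketo ester chain). The chain methylene between the two carbonyls is the most acidic site, so acylation through C4a competes with O-acylation and retro-Claisen cleavage. The dihydropyranone is a vinylogous ester that can ring-open by β-elimination under alkoxide, which endangers C2 in the key step itself.
- Comparison: the chosen route is shorter and puts its risk in a step that leaves the stereocentre alone.

Key step: step 11

Remark on the chemistry: the sense of induction of the pyridine–oxazoline ligand on chromone 9 is taken to follow the facial model established for cyclic enones and chromones, in which the (S)-ligand leads to (2R)-flavanones; the (R)-ligand is therefore used to reach (2S).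

## Route

Step 1
Reactants: 1 2,4-dihydroxyacetophenone; 2 2-methylbut-3-yn-2-ol
Product: 4 1-[2-hydroxy-4-(2-methylbut-3-yn-2-yloxy)phenyl]ethanone, via 2-methylbut-3-yn-2-yl trifluoroacetate 3 (not isolated)
Conditions: 2, (CF3CO)2O, DBU, MeCN, –5 °C; then 1, DBU, CuCl2·2H2O (cat.), MeCN, 0 °C
Reagents that add atoms: none
Why: Copper-catalysed propargylic etherification of a tertiary propargylic ester (copper acetylide pathway) gives the hindered tertiary aryl ether without allene formation. Only the 4-hydroxyl reacts, because the 2-hydroxyl is held in the hydrogen bond to the acetyl group and is less acidic and less nucleophilic.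

Step 2
Reactants: 4 1-[2-hydroxy-4-(2-methylbut-3-yn-2-yloxy)phenyl]ethanone
Product: 5 1-[2-hydroxy-4-(2-methylbut-3-en-2-yloxy)phenyl]ethanone
Conditions: H2 (1 atm), Pd/CaCO3 poisoned with Pb(OAc)2, quinoline, EtOAc, rt
Reagents that add atoms: none
Why: Lindlar semihydrogenation stops at the alkene because the poisoned palladium surface binds the terminal alkyne much more strongly than the resulting 1,1-dimethylallyl ether; the aryl ketone is inert.

Step 3
Reactants: 5 1-[2-hydroxy-4-(2-methylbut-3-en-2-yloxy)phenyl]ethanone
Product: 6 1-[2,4-dihydroxy-3-(3-methylbut-2-enyl)phenyl]ethanone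
Conditions: PhNEt2, 140–160 °C
Reagents that add atoms: none
Why: Aromatic Claisen rearrangement ([3,3]) inverts the allyl unit, so the tertiary ether gives the linear prenyl group on carbon. The hydrogen-bonded 2-hydroxy ketone fixes more double-bond character in the C3–C4 bond, which should steer migration to C3 between the two oxygens in preference to C5; the para position carries the acetyl group.

Step 4
Reactants: 6 1-[2,4-dihydroxy-3-(3-methylbut-2-enyl)phenyl]ethanone
Product: 7 1-[2-hydroxy-4-(methoxymethoxy)-3-(3-methylbut-2-enyl)phenyl]ethanone
Conditions: MOMCl (1.1 equiv), K2CO3, acetone, 0 °C to rt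
Reagents that add atoms: chloromethyl methyl ether, COCCl
Why: O-Alkylation of a phenoxide with an α-chloro ether. Under weak base only the non-chelated 4-hydroxyl is deprotonated and alkylated, which leaves the 2-hydroxyl free for the ring closure.

Step 5
Reactants: 7 1-[2-hydroxy-4-(methoxymethoxy)-3-(3-methylbut-2-enyl)phenyl]ethanone
Product: 9 7-(methoxymethoxy)-8-(3-methylbut-2-enyl)-4H-chromen-4-one, via enaminone 8 (not isolated)
Conditions: Me2NCH(OMe)2, toluene, 90 °C; concentrate; then AcOH, 60 °C
Reagents that add atoms: N,N-dimethylformamide dimethyl acetal, COC(OC)N(C)C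
Why: Enaminone route to chromones: the acetyl methyl condenses with the amide acetal, then the phenol adds to the β-carbon and dimethylamine is expelled. Acetic acid should be acidic enough for this closure but too weak to cleave the aryl acetal or to add the phenol across the prenyl alkene.

Step 6
Reactants: 10 catechol
Product: 11 1,2-bis(methoxymethoxy)benzene
Conditions: MOMCl (2.5 equiv), i-Pr2NEt, CH2Cl2, 0 °C to rt
Reagents that add atoms: chloromethyl methyl ether, COCCl
Why: Standard double O-alkylation of a catechol with an α-chloro ether under amine base.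

Step 7
Reactants: 11 1,2-bis(methoxymethoxy)benzene
Product: 13 1,2-bis(methoxymethoxy)-3-(3-methylbut-2-enyl)benzene, via aryllithium 12 (not isolated)
Conditions: n-BuLi, TMEDA, THF, 0 °C; then CuI (10 mol%), prenyl bromide, –78 °C to rt
Reagents that add atoms: 1-bromo-3-methylbut-2-ene (prenyl bromide), CC(C)=CCBr
Why: Directed ortho-metalation: the acetal oxygens bind lithium and acidify the adjacent ring C–H. Copper-catalysed substitution at the primary carbon of the allylic bromide should give the linear prenyl arene and not the tertiary isomer.

Step 8
Reactants: 13 1,2-bis(methoxymethoxy)-3-(3-methylbut-2-enyl)benzene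
Product: 14 2-[3,4-bis(methoxymethoxy)-5-(3-methylbut-2-enyl)phenyl]-4,4,5,5-tetramethyl-1,3,2-dioxaborolane
Conditions: [Ir(OMe)(cod)]2 (1.5 mol%), 4,4'-di-tert-butyl-2,2'-bipyridine (3 mol%), B2pin2 (1.0 equiv), THF, 70 °C
Reagents that add atoms: bis(pinacolato)diboron, CC1(C)OB(OC1(C)C)B1OC(C)(C)C(C)(C)O1
Why: Sterically governed aromatic C–H borylation by a bipyridine tris(boryl) complex of trivalent iridium. Of the three ring C–H bonds only the one meta to both the prenyl group and the outer acetal has no ortho substituent, and this is the future C1'; the trisubstituted alkene is a poor substrate for the iridium boryl.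

Step 9
Reactants: 14 2-[3,4-bis(methoxymethoxy)-5-(3-methylbut-2-enyl)phenyl]-4,4,5,5-tetramethyl-1,3,2-dioxaborolane
Product: 15 [3,4-bis(methoxymethoxy)-5-(3-methylbut-2-enyl)phenyl]boronic acid
Conditions: NaIO4, NH4OAc, acetone/H2O (1:1), rt
Reagents that add atoms: water, O
Why: NaIO4 cleaves the pinacol released in the hydrolysis equilibrium and so drives the boronic ester to the free acid. The buffered, near-neutral medium spares the acetals and the alkene.

Step 10
Reactants: 9 7-(methoxymethoxy)-8-(3-methylbut-2-enyl)-4H-chromen-4-one; 15 [3,4-bis(methoxymethoxy)-5-(3-methylbut-2-enyl)phenyl]boronic acid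
Product: 16 (2S)-2-[3,4-bis(methoxymethoxy)-5-(3-methylbut-2-enyl)phenyl]-7-(methoxymethoxy)-8-(3-methylbut-2-enyl)chroman-4-one
Conditions: Pd(OCOCF3)2 (5 mol%), (R)-4-tert-butyl-2-(pyridin-2-yl)-4,5-dihydrooxazole (6 mol%), NH4PF6 (30 mol%), H2O (5 equiv), ClCH2CH2Cl, 60 °C
Reagents that add atoms: none
Why: Palladium-catalysed asymmetric conjugate addition of an arylboronic acid to a chromone: transmetalation to cationic divalent palladium, insertion of C2=C3 into the Pd–aryl bond, then protonolysis of the palladium enolate by water, which gives the flavanone and not the flavone. The C2 stereocentre is set in the insertion by the tert-butyl group of the ligand, and the (R)-ligand should deliver the aryl group to the face that gives (2S).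

Step 11
Reactants: 16 (2S)-2-[3,4-bis(methoxymethoxy)-5-(3-methylbut-2-enyl)phenyl]-7-(methoxymethoxy)-8-(3-methylbut-2-enyl)chroman-4-one
Product: 18 (2S)-2-[3,4-bis(methoxymethoxy)-5-(3-methylbut-2-enyl)phenyl]-5-hydroxy-7-(methoxymethoxy)-8-(3-methylbut-2-enyl)chroman-4-one, via C5 pinacol boronate 17 (not isolated)
Conditions: [Ir(OMe)(cod)]2 (5 mol%), AsPh3 (20 mol%), B2pin2 (1.2 equiv), octane, 110 °C; then NaBO3·4H2O, THF/H2O, 0 °C to rt; pH 7 buffer work-up
Reagents that add atoms: sodium perborate tetrahydrate NaBO3·4H2O, [Na+].[Na+].O[B-]1(O)OO[B-](O)(O)OO1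
Why: [Ir(OMe)(cod)]2, B2pin2 and the weakly donating AsPh3 give a coordinatively unsaturated boryl complex of trivalent iridium; the C4 carbonyl oxygen of 16 binds at the open site, the metal cleaves the peri C5–H bond to a five-membered iridacycle (Ir, O, C4, C4a, C5), and reductive elimination forms the C5–B bond of 17. NaBO3 then puts a peroxide oxygen on boron, the aryl group migrates from boron to oxygen, and hydrolysis gives the C5 phenol hydrogen-bonded to the C4 carbonyl. The closest known reaction type is the iridium-catalysed ketone-directed ortho C–H borylation of aryl ketones followed by oxidation of the boronate. No ring is closed and no stereocentre is formed; C2 is not involved, and enolisation at C3 would not affect it. The step needs site selectivity for C5 over C6, C2' and C6': C2' and C6' each have two ortho substituents, C6 lies next to the 7-acetal and outside the chelate, and this ligand set is a poor catalyst for undirected borylation. The second ortho position of the ketone is the ring-fusion carbon C8a, so double borylation cannot occur. Chemoselectivity over the two prenyl groups rests on the low reactivity of trisubstituted alkenes toward iridium boryl and hydride species, and the acetal oxygens are weaker donors than the ketone. The oxidation is kept cold and short and is quenched into neutral buffer so that base-induced opening of ring C, the path to racemisation at C2, is avoided.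

Step 12
Reactants: 18 (2S)-2-[3,4-bis(methoxymethoxy)-5-(3-methylbut-2-enyl)phenyl]-5-hydroxy-7-(methoxymethoxy)-8-(3-methylbut-2-enyl)chroman-4-one
Product: 19 (2S)-2-[3,4-dihydroxy-5-(3-methylbut-2-enyl)phenyl]-5,7-dihydroxy-8-(3-methylbut-2-enyl)chroman-4-one
Conditions: 3 M aq. HCl, MeOH, 45 °C
Reagents that add atoms: none
Why: Acid-catalysed acetal exchange with methanol releases the three phenols and dimethoxymethane. Dilute acid at moderate temperature is chosen so that deprotection should outrun addition of the phenols to the prenyl alkenes and acid-catalysed opening of ring C.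

## Compound list

1 | 2,4-dihydroxyacetophenone | CC(=O)c1ccc(O)cc1O | starting material
2 | 2-methylbut-3-yn-2-ol | CC(C)(O)C#C | starting material
3 | 2-methylbut-3-yn-2-yl trifluoroacetate | CC(C)(OC(=O)C(F)(F)F)C#C | intermediate (not isolated)
4 | 1-[2-hydroxy-4-(2-methylbut-3-yn-2-yloxy)phenyl]ethanone | CC(=O)c1ccc(OC(C)(C)C#C)cc1O | intermediate
5 | 1-[2-hydroxy-4-(2-methylbut-3-en-2-yloxy)phenyl]ethanone | CC(=O)c1ccc(OC(C)(C)C=C)cc1O | intermediate
6 | 1-[2,4-dihydroxy-3-(3-methylbut-2-enyl)phenyl]ethanone | CC(=O)c1ccc(O)c(CC=C(C)C)c1O | intermediate
7 | 1-[2-hydroxy-4-(methoxymethoxy)-3-(3-methylbut-2-enyl)phenyl]ethanone | CC(=O)c1ccc(OCOC)c(CC=C(C)C)c1O | intermediate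
8 | (E)-3-(dimethylamino)-1-[2-hydroxy-4-(methoxymethoxy)-3-(3-methylbut-2-enyl)phenyl]prop-2-en-1-one | CN(C)/C=C/C(=O)c1ccc(OCOC)c(CC=C(C)C)c1O | intermediate (not isolated)
9 | 7-(methoxymethoxy)-8-(3-methylbut-2-enyl)-4H-chromen-4-one | O=c1ccoc2c(CC=C(C)C)c(OCOC)ccc12 | intermediate
10 | catechol (benzene-1,2-diol) | Oc1ccccc1O | starting material
11 | 1,2-bis(methoxymethoxy)benzene | COCOc1ccccc1OCOC | intermediate
12 | [2,3-bis(methoxymethoxy)phenyl]lithium | [Li]c1cccc(OCOC)c1OCOC | intermediate (not isolated)
13 | 1,2-bis(methoxymethoxy)-3-(3-methylbut-2-enyl)benzene | COCOc1cccc(CC=C(C)C)c1OCOC | intermediate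
14 | 2-[3,4-bis(methoxymethoxy)-5-(3-methylbut-2-enyl)phenyl]-4,4,5,5-tetramethyl-1,3,2-dioxaborolane | CC(C)=CCc1cc(B2OC(C)(C)C(C)(C)O2)cc(OCOC)c1OCOC | intermediate
15 | [3,4-bis(methoxymethoxy)-5-(3-methylbut-2-enyl)phenyl]boronic acid | CC(C)=CCc1cc(B(O)O)cc(OCOC)c1OCOC | intermediate
16 | (2S)-2-[3,4-bis(methoxymethoxy)-5-(3-methylbut-2-enyl)phenyl]-7-(methoxymethoxy)-8-(3-methylbut-2-enyl)chroman-4-one | CC(C)=CCc1cc([C@@H]2CC(=O)c3ccc(OCOC)c(CC=C(C)C)c3O2)cc(OCOC)c1OCOC | intermediate
17 | (2S)-2-[3,4-bis(methoxymethoxy)-5-(3-methylbut-2-enyl)phenyl]-7-(methoxymethoxy)-8-(3-methylbut-2-enyl)-5-(4,4,5,5-tetramethyl-1,3,2-dioxaborolan-2-yl)chroman-4-one | CC(C)=CCc1cc([C@@H]2CC(=O)c3c(B4OC(C)(C)C(C)(C)O4)cc(OCOC)c(CC=C(C)C)c3O2)cc(OCOC)c1OCOC | intermediate (not isolated)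
18 | (2S)-2-[3,4-bis(methoxymethoxy)-5-(3-methylbut-2-enyl)phenyl]-5-hydroxy-7-(methoxymethoxy)-8-(3-methylbut-2-enyl)chroman-4-one | CC(C)=CCc1cc([C@@H]2CC(=O)c3c(O)cc(OCOC)c(CC=C(C)C)c3O2)cc(OCOC)c1OCOC | intermediate
19 | (2S)-2-[3,4-dihydroxy-5-(3-methylbut-2-enyl)phenyl]-5,7-dihydroxy-8-(3-methylbut-2-enyl)chroman-4-one | CC(C)=CCc1cc([C@@H]2CC(=O)c3c(O)cc(O)c(CC=C(C)C)c3O2)cc(O)c1O | target

## Step count and least certain steps

Total: 12 steps. Longest linear sequence: 8 steps (steps 1–5, 10, 11, 12); the ring B branch contributes steps 6–9.

**Step 11 (key step).** The most likely failure is that chelation by the chromanone carbonyl does not outcompete binding of the iridium centre by the two prenyl alkenes or the acetal oxygens, so that C–H activation is slow or unselective. Alkene hydroboration by the pinacolborane formed, protodeboronation of the ortho-acyl boronate before oxidation, and partial racemisation by base-induced ring opening during the perborate stage are the other ways it can go wrong. The electron-poor phosphine P[3,5-(CF3)2C6H3]3 is the second ligand of the same kind to try.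

The fallback gives up the late oxygenation and carries the C5 oxygen from the start; it sets out from boronic acid 15 and comes back to the route at 19. Commercial 2,4,6-trihydroxyacetophenone is C-prenylated with prenyl bromide and DBU in THF to 1-[2,4,6-trihydroxy-3-(3-methylbut-2-enyl)phenyl]ethanone F1. MOMCl and i-Pr2NEt (2.2 equiv) protect the free 4-hydroxyl and the less hindered of the two chelated hydroxyls, giving 1-[2-hydroxy-4,6-bis(methoxymethoxy)-3-(3-methylbut-2-enyl)phenyl]ethanone F2. The amide acetal condensation of step 5 gives (E)-3-(dimethylamino)-1-[2-hydroxy-4,6-bis(methoxymethoxy)-3-(3-methylbut-2-enyl)phenyl]prop-2-en-1-one F3, which closes in acetic acid to 5,7-bis(methoxymethoxy)-8-(3-methylbut-2-enyl)-4H-chromen-4-one F4. Conjugate addition of 15 under the conditions of step 10 gives (2S)-2-[3,4-bis(methoxymethoxy)-5-(3-methylbut-2-enyl)phenyl]-5,7-bis(methoxymethoxy)-8-(3-methylbut-2-enyl)chroman-4-one F5, and acid methanolysis as in step 12 gives 19. The price is that the prenyl position now depends on which chelated hydroxyl is capped, so an isomer separation at F2 has to be expected.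

**Step 10.** Slow insertion into the electron-rich chromone would let protodeboronation of the electron-rich boronic acid and loss of acetal groups in the mildly acidic aqueous medium compete, and facial selectivity on this 8-substituted chromone may be lower than on simple chromones.

The fallback replaces catalyst control by resolution; it sets out from 9 and 15 and comes back at 16. Addition with an achiral catalyst (Pd(OCOCF3)2 with 2,2'-bipyridine) gives racemic 2-[3,4-bis(methoxymethoxy)-5-(3-methylbut-2-enyl)phenyl]-7-(methoxymethoxy)-8-(3-methylbut-2-enyl)chroman-4-one F6, which is separated on a chiral stationary phase. The unwanted half of F6 is racemised with weak base through opening and reclosure of ring C and recycled.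

**Step 12.** The likely failure is acid-promoted addition of the freed 7- and 4'-hydroxyls across the adjacent prenyl alkenes, together with some acid-catalysed ring opening and loss of configuration at C2.

The fallback avoids protic acid; it sets out from 18 and comes back at 19. TMSOTf and 2,2'-bipyridyl in CH2Cl2 (0 °C to rt) exchange the aryl acetals, and silylate the free 5-hydroxyl, under buffered non-protic conditions to give (2S)-2-[3,4-bis(trimethylsilyloxy)-5-(3-methylbut-2-enyl)phenyl]-5,7-bis(trimethylsilyloxy)-8-(3-methylbut-2-enyl)chroman-4-one F7. Neutral aqueous THF then hydrolyses the silyl ethers to 19.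

**Step 5.** The acid stage may cleave the 4-acetal or add the free 2-hydroxyl across the neighbouring prenyl alkene before the pyranone ring closes.

The fallback closes the ring without acid; it sets out from 7 and comes back at 9. Formylation of the acetyl group with NaH and ethyl formate in THF gives, after neutral work-up, the cyclic hemiacetal 2-hydroxy-7-(methoxymethoxy)-8-(3-methylbut-2-enyl)chroman-4-one F8, which is dehydrated through its mesylate (MsCl, Et3N, CH2Cl2, 0 °C) to 9.

## Further compounds

F1 | step 11 | 1-[2,4,6-trihydroxy-3-(3-methylbut-2-enyl)phenyl]ethanone | CC(=O)c1c(O)cc(O)c(CC=C(C)C)c1O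
F2 | step 11 | 1-[2-hydroxy-4,6-bis(methoxymethoxy)-3-(3-methylbut-2-enyl)phenyl]ethanone | CC(=O)c1c(OCOC)cc(OCOC)c(CC=C(C)C)c1O
F3 | step 11 | (E)-3-(dimethylamino)-1-[2-hydroxy-4,6-bis(methoxymethoxy)-3-(3-methylbut-2-enyl)phenyl]prop-2-en-1-one | CN(C)/C=C/C(=O)c1c(OCOC)cc(OCOC)c(CC=C(C)C)c1O
F4 | step 11 | 5,7-bis(methoxymethoxy)-8-(3-methylbut-2-enyl)-4H-chromen-4-one | O=c1ccoc2c(CC=C(C)C)c(OCOC)cc(OCOC)c12
F5 | step 11 | (2S)-2-[3,4-bis(methoxymethoxy)-5-(3-methylbut-2-enyl)phenyl]-5,7-bis(methoxymethoxy)-8-(3-methylbut-2-enyl)chroman-4-one | CC(C)=CCc1cc([C@@H]2CC(=O)c3c(OCOC)cc(OCOC)c(CC=C(C)C)c3O2)cc(OCOC)c1OCOC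
F6 | step 10 | racemic 2-[3,4-bis(methoxymethoxy)-5-(3-methylbut-2-enyl)phenyl]-7-(methoxymethoxy)-8-(3-methylbut-2-enyl)chroman-4-one | CC(C)=CCc1cc(C2CC(=O)c3ccc(OCOC)c(CC=C(C)C)c3O2)cc(OCOC)c1OCOC
F7 | step 12 | (2S)-2-[3,4-bis(trimethylsilyloxy)-5-(3-methylbut-2-enyl)phenyl]-5,7-bis(trimethylsilyloxy)-8-(3-methylbut-2-enyl)chroman-4-one | CC(C)=CCc1cc([C@@H]2CC(=O)c3c(O[Si](C)(C)C)cc(O[Si](C)(C)C)c(CC=C(C)C)c3O2)cc(O[Si](C)(C)C)c1O[Si](C)(C)C
F8 | step 5 | 2-hydroxy-7-(methoxymethoxy)-8-(3-methylbut-2-enyl)chroman-4-one (racemic hemiacetal) | O=C1CC(O)Oc2c(CC=C(C)C)c(OCOC)ccc12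
A1 | alternative 1 | 2-iodo-3,5-bis(methoxymethoxy)-6-(3-methylbut-2-enyl)phenol | Oc1c(I)c(OCOC)cc(OCOC)c1CC=C(C)C
A2 | alternative 1 | 5-ethynyl-1,2-bis(methoxymethoxy)-3-(3-methylbut-2-enyl)benzene | C#Cc1cc(CC=C(C)C)c(OCOC)c(OCOC)c1
A3 | alternative 1 | 2-[3,4-bis(methoxymethoxy)-5-(3-methylbut-2-enyl)phenyl]-5,7-bis(methoxymethoxy)-8-(3-methylbut-2-enyl)-4H-chromen-4-one | CC(C)=CCc1cc(-c2cc(=O)c3c(OCOC)cc(OCOC)c(CC=C(C)C)c3o2)cc(OCOC)c1OCOC
A4 | alternative 2 | 1-{2-{[3,4-bis(tert-butyldimethylsilyloxy)-5-(3-methylbut-2-enyl)phenyl]methoxy}-4,6-bis(tert-butyldimethylsilyloxy)-3-(3-methylbut-2-enyl)phenyl}-2-diazoethanone | [N-]=[N+]=CC(=O)c1c(O[Si](C)(C)C(C)(C)C)cc(O[Si](C)(C)C(C)(C)C)c(CC=C(C)C)c1OCc1cc(CC=C(C)C)c(O[Si](C)(C)C(C)(C)C)c(O[Si](C)(C)C(C)(C)C)c1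
A5 | alternative 2 | (2S)-2-[3,4-bis(tert-butyldimethylsilyloxy)-5-(3-methylbut-2-enyl)phenyl]-5,7-bis(tert-butyldimethylsilyloxy)-8-(3-methylbut-2-enyl)chroman-4-one | CC(C)=CCc1cc([C@@H]2CC(=O)c3c(O[Si](C)(C)C(C)(C)C)cc(O[Si](C)(C)C(C)(C)C)c(CC=C(C)C)c3O2)cc(O[Si](C)(C)C(C)(C)C)c1O[Si](C)(C)C(C)(C)C
A6 | alternative 3 | methyl 4-{(2S)-2-[3,4-bis(methoxymethoxy)-5-(3-methylbut-2-enyl)phenyl]-4-oxo-3,4-dihydro-2H-pyran-6-yl}-7-methyl-3-oxooct-6-enoate | COC(=O)CC(=O)C(CC=C(C)C)C1=CC(=O)C[C@@H](c2cc(CC=C(C)C)c(OCOC)c(OCOC)c2)O1
A7 | alternative 3 | (2S)-2-[3,4-bis(methoxymethoxy)-5-(3-methylbut-2-enyl)phenyl]-5,7-dihydroxy-8-(3-methylbut-2-enyl)chroman-4-one | CC(C)=CCc1cc([C@@H]2CC(=O)c3c(O)cc(O)c(CC=C(C)C)c3O2)cc(OCOC)c1OCOC
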